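**Retrosynthetic overview**

1. Target 25 comes from bis-benzyl ether 24 by hydrogenolysis. The C3 hydroxyl is put on flavone 21 by C3 lithiation, boration and oxidation. O5 and O7 are told apart on diol 19 through the hydrogen bond from the 5-OH to the C4 carbonyl.
2. Ring C, the only ring that is built, is closed by a palladium-catalysed union of iodophenol 5, carbon monoxide 15 and arylacetylene 14. This forms C4a–C4, C4–C3 and O1–C2 in one flask.
3. The feature used: C4 is an isolated carbonyl carbon between C4a and C3, so it can come from CO. The ring A oxygens on C8a, C7 and C5 lie mirror-symmetrically about the C6 methoxy, so ring A can enter as a symmetric phenol whose two ortho positions are identical.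
4. Iodophenol 5 comes from 2-methoxyresorcinol by bis-MOM protection, iridium C–H borylation/oxidation and mono-iodination. Alkyne 14 comes from the (R)-Roche ester (the only stereocentre, from the chiral pool) by B-alkyl Suzuki coupling at the C–I bond of 4-bromo-2-iodoanisole, then Sonogashira ethynylation at C–Br.
5. Ring order: rings A and B are purchased as benzenes; ring C is formed in step 10.

Key step: step 10

Remark: the side-chain stereocentre is carried unchanged from methyl (R)-3-hydroxy-2-methylpropanoate. Its descriptor switches between R and S along the route only because CIP priorities change, never because the spatial arrangement changes.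

**Route**

Step 1
Reactants: 1 2-methoxybenzene-1,3-diol
Product: 2 2-methoxy-1,3-bis(methoxymethoxy)benzene
Conditions: MOMCl (2.5 equiv), i-Pr2NEt, CH2Cl2, 0 °C → rt
Reagents that add atoms: chloromethyl methyl ether, COCCl
Why: Double Williamson-type O-alkylation of the two equivalent phenols by the activated α-chloro ether under amine base should give the symmetric bis-MOM ether.

Step 2
Reactants: 2 2-methoxy-1,3-bis(methoxymethoxy)benzene
Product: 4 4-methoxy-3,5-bis(methoxymethoxy)phenol, via aryl pinacol boronate 3 (not isolated)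
Conditions: [Ir(OMe)(cod)]2 (1.5 mol %), 4,4'-di-tert-butyl-2,2'-bipyridine (3 mol %), B2pin2 (0.6 equiv), THF, 80 °C; then 30% aq H2O2, aq NaOH, 0 °C; NH4Cl work-up
Reagents that add atoms: hydrogen peroxide, OO (phenol oxygen of 4); bis(pinacolato)diboron, CC1(C)OB(OC1(C)C)B1OC(C)(C)C(C)(C)O1 (boryl group of intermediate 3 only)
Why: Iridium-catalysed C–H borylation is sterically governed and C5 is the only ring C–H without an ortho substituent, and the aryl boronate is then oxidised to the phenol by basic peroxide (boron-to-oxygen 1,2-aryl shift), conditions to which MOM acetals are inert.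

Step 3
Reactants: 4 4-methoxy-3,5-bis(methoxymethoxy)phenol
Product: 5 2-iodo-4-methoxy-3,5-bis(methoxymethoxy)phenol
Conditions: N-iodosuccinimide (1.0 equiv), DMF, −10 → 0 °C, dark
Reagents that add atoms: N-iodosuccinimide, O=C1CCC(=O)N1I
Why: Electrophilic aromatic iodination of a strongly activated phenol whose two free ring positions are equivalent (each ortho to the hydroxyl), so one equivalent of iodinating agent at low temperature can only give this mono-iodide.

Step 4
Reactants: 6 methyl (R)-3-hydroxy-2-methylpropanoate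
Product: 7 methyl (R)-3-(benzyloxy)-2-methylpropanoate
Conditions: benzyl 2,2,2-trichloroacetimidate (1.3 equiv), TfOH (cat.), CH2Cl2/cyclohexane, 0 °C → rt
Reagents that add atoms: benzyl 2,2,2-trichloroacetimidate, N=C(OCc1ccccc1)C(Cl)(Cl)Cl
Why: Acid-catalysed O-benzylation with the trichloroacetimidate avoids base, so the α-stereocentre of the β-hydroxy ester is not epimerised and no β-elimination occurs.

Step 5
Reactants: 7 methyl (R)-3-(benzyloxy)-2-methylpropanoate
Product: 8 (R)-3-(benzyloxy)-2-methylpropanal
Conditions: i-Bu2AlH (1.1 equiv), CH2Cl2, −78 °C; aq potassium sodium tartrate; crude product used at once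
Reagents that add atoms: none
Why: Partial ester reduction by the aluminium hydride at −78 °C stops at the tetrahedral aluminium hemiacetal, which releases the aldehyde only on work-up, and immediate use protects the α-stereocentre.

Step 6
Reactants: 8 (R)-3-(benzyloxy)-2-methylpropanal
Product: 9 (S)-{[(2-methylbut-3-en-1-yl)oxy]methyl}benzene
Conditions: Ph3PCH3Br, KN(SiMe3)2, THF, 0 °C; then 8, −78 → 0 °C
Reagents that add atoms: methyltriphenylphosphonium bromide, C[P+](c1ccccc1)(c1ccccc1)c1ccccc1.[Br-]
Why: Wittig methylenation with the non-stabilised ylide is fast at low temperature, so the carbonyl should be consumed before enolisation can erode the adjacent stereocentre, whose spatial arrangement is carried over unchanged.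

Step 7
Reactants: 9 (S)-{[(2-methylbut-3-en-1-yl)oxy]methyl}benzene; 10 4-bromo-2-iodo-1-methoxybenzene
Product: 12 2-[(3S)-4-(benzyloxy)-3-methylbutyl]-4-bromo-1-methoxybenzene, via B-alkyl-9-BBN adduct 11 (not isolated)
Conditions: 9-BBN-H (1.1 equiv), THF, 0 °C → rt; then 10, PdCl2(dppf) (3 mol %), 3 M aq K3PO4, DMF, rt → 45 °C
Reagents that add atoms: 9-borabicyclo[3.3.1]nonane, B1C2CCCC1CCC2 (boryl group of intermediate 11 only; only hydrogen from it remains in 12)
Why: Anti-Markovnikov hydroboration places boron on the terminal carbon and the B-alkyl Suzuki–Miyaura coupling then engages only the C–I bond of 10, because zerovalent palladium inserts into aryl iodides much faster than into aryl bromides near room temperature, with the stereocentre a spectator.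

Step 8
Reactants: 12 2-[(3S)-4-(benzyloxy)-3-methylbutyl]-4-bromo-1-methoxybenzene
Product: 13 ({3-[(3S)-4-(benzyloxy)-3-methylbutyl]-4-methoxyphenyl}ethynyl)trimethylsilane
Conditions: ethynyltrimethylsilane (1.5 equiv), Pd(PhCN)2Cl2 (3 mol %), [HP(t-Bu)3]BF4 (6 mol %), CuI (2 mol %), i-Pr2NH, 1,4-dioxane, rt → 45 °C
Reagents that add atoms: ethynyltrimethylsilane, C#C[Si](C)(C)C
Why: Sonogashira coupling of the remaining aryl bromide, for which the bulky electron-rich phosphine allows oxidative addition into the electron-rich C–Br bond under mild conditions.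

Step 9
Reactants: 13 ({3-[(3S)-4-(benzyloxy)-3-methylbutyl]-4-methoxyphenyl}ethynyl)trimethylsilane
Product: 14 2-[(3S)-4-(benzyloxy)-3-methylbutyl]-4-ethynyl-1-methoxybenzene
Conditions: K2CO3, MeOH, rt
Reagents that add atoms: none
Why: Methoxide-mediated protodesilylation of the alkynyl C–Si bond should free the terminal alkyne without touching the benzyl or methyl ethers.

Step 10
Reactants: 5 2-iodo-4-methoxy-3,5-bis(methoxymethoxy)phenol; 14 2-[(3S)-4-(benzyloxy)-3-methylbutyl]-4-ethynyl-1-methoxybenzene; 15 carbon monoxide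
Product: 18 2-{3-[(3S)-4-(benzyloxy)-3-methylbutyl]-4-methoxyphenyl}-6-methoxy-5,7-bis(methoxymethoxy)-4H-chromen-4-one, via o-hydroxyaryl ynone 16 (not isolated), via diethylamino enaminone 17 (not isolated)
Conditions: PdCl2(dppf) (5 mol %), CO (10 bar), Et2NH, 100 °C
Reagents that add atoms: diethylamine, CCNCC (enters intermediate 17 and leaves again; all atoms of 18 come from 5, 14 and 15)
Why: Zerovalent palladium, formed from PdCl2(dppf) under CO and amine, inserts into the C–I bond of 5, CO insertion gives the aroylpalladium iodide, and amine-assisted transfer of the acetylide of 14 followed by reductive elimination gives ynone 16 (C4a–C4 and C4–C3). Diethylamine then adds in conjugate fashion to 16 to give enaminone 17, and the ortho phenol oxygen attacks the β-carbon with loss of the amine (addition–elimination), closing ring C through O1–C2 in a six-membered, 6-endo mode. The closest known reaction type is the palladium-catalysed carbonylative Sonogashira coupling and cyclisation of o-iodophenols with terminal arylacetylenes in diethylamine, an established flavone synthesis. No stereocentre is formed and the side-chain stereocentre is remote from every reacting site. The step needs carbonylative coupling in place of direct coupling (secured by CO pressure, the chelating dppf ligand and the absence of copper), six-membered flavone closure in place of five-membered aurone closure (secured by routing the cyclisation through amine adduct 17), and a single ring A regiochemistry (secured because 5 derives from a symmetric phenol with one kind of ortho position, so the C5/C6/C7 oxygen pattern cannot be misplaced). The MOM acetals and the benzyl ether are inert to the basic medium.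

Step 11
Reactants: 18 2-{3-[(3S)-4-(benzyloxy)-3-methylbutyl]-4-methoxyphenyl}-6-methoxy-5,7-bis(methoxymethoxy)-4H-chromen-4-one
Product: 19 2-{3-[(3S)-4-(benzyloxy)-3-methylbutyl]-4-methoxyphenyl}-5,7-dihydroxy-6-methoxy-4H-chromen-4-one
Conditions: 3 M aq HCl, MeOH/THF, 50 °C
Reagents that add atoms: none
Why: Acid-catalysed acetal cleavage (transacetalisation to methanol) removes both MOM groups, while the aryl methyl ethers, the alkyl benzyl ether and the chromone are stable to dilute methanolic HCl.

Step 12
Reactants: 19 2-{3-[(3S)-4-(benzyloxy)-3-methylbutyl]-4-methoxyphenyl}-5,7-dihydroxy-6-methoxy-4H-chromen-4-one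
Product: 20 7-(benzyloxy)-2-{3-[(3S)-4-(benzyloxy)-3-methylbutyl]-4-methoxyphenyl}-5-hydroxy-6-methoxy-4H-chromen-4-one
Conditions: BnBr (1.05 equiv), K2CO3 (1.2 equiv), acetone, rt → 40 °C
Reagents that add atoms: benzyl bromide, BrCc1ccccc1
Why: Williamson etherification selective for the 7-hydroxyl, the more acidic and unencumbered phenol, because the 5-hydroxyl is held in a hydrogen bond to the C4 carbonyl and reacts only under more forcing conditions.

Step 13
Reactants: 20 7-(benzyloxy)-2-{3-[(3S)-4-(benzyloxy)-3-methylbutyl]-4-methoxyphenyl}-5-hydroxy-6-methoxy-4H-chromen-4-one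
Product: 21 7-(benzyloxy)-2-{3-[(3S)-4-(benzyloxy)-3-methylbutyl]-4-methoxyphenyl}-5,6-dimethoxy-4H-chromen-4-one
Conditions: MeI (excess), Cs2CO3, DMF, 50 °C
Reagents that add atoms: iodomethane, CI
Why: Williamson O-methylation of the chelated 5-hydroxyl, now the only acidic site, which the caesium base and excess iodomethane in a dipolar aprotic solvent should drive to completion.

Step 14
Reactants: 21 7-(benzyloxy)-2-{3-[(3S)-4-(benzyloxy)-3-methylbutyl]-4-methoxyphenyl}-5,6-dimethoxy-4H-chromen-4-one
Product: 24 7-(benzyloxy)-2-{3-[(3S)-4-(benzyloxy)-3-methylbutyl]-4-methoxyphenyl}-3-hydroxy-5,6-dimethoxy-4H-chromen-4-one, via 3-lithioflavone 22 (not isolated), via 3-(dimethoxyboryl)flavone 23 (not isolated)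
Conditions: LiN(i-Pr)2 (1.5 equiv), THF, −78 °C; B(OMe)3 (3 equiv), −78 → 0 °C; AcOH, 30% aq H2O2, 0 °C → rt
Reagents that add atoms: hydrogen peroxide, OO (C3 oxygen of 24); lithium diisopropylamide, [Li+].CC(C)[N-]C(C)C (lithium of intermediate 22 only); trimethyl borate, COB(OC)OC (boryl group of intermediate 23 only)
Why: Deprotonation of the flavone at C3 by the lithium amide at −78 °C, trapping with trimethyl borate and oxidative C–B to C–O conversion (boron-to-oxygen 1,2-shift) is an established flavone-to-flavonol sequence, and 21 carries no other acidic hydrogen.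

Step 15
Reactants: 24 7-(benzyloxy)-2-{3-[(3S)-4-(benzyloxy)-3-methylbutyl]-4-methoxyphenyl}-3-hydroxy-5,6-dimethoxy-4H-chromen-4-one
Product: 25 3,7-dihydroxy-2-{3-[(3S)-4-hydroxy-3-methylbutyl]-4-methoxyphenyl}-5,6-dimethoxy-4H-chromen-4-one
Conditions: H2 (1 atm), Pd(OH)2/C, EtOAc/MeOH, rt
Reagents that add atoms: none
Why: Catalytic hydrogenolysis cleaves both benzylic C–O bonds (aryl benzyl and primary alkyl benzyl ether), while the flavonol nucleus, a vinylogous ester within an aromatic pyranone, should not be reduced at atmospheric pressure and the stereocentre is untouched.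

**Compound list**

1 | 2-methoxybenzene-1,3-diol | COc1c(O)cccc1O | starting material
2 | 2-methoxy-1,3-bis(methoxymethoxy)benzene | COCOc1cccc(OCOC)c1OC | intermediate
3 | 2-[4-methoxy-3,5-bis(methoxymethoxy)phenyl]-4,4,5,5-tetramethyl-1,3,2-dioxaborolane | COCOc1cc(B2OC(C)(C)C(C)(C)O2)cc(OCOC)c1OC | intermediate
4 | 4-methoxy-3,5-bis(methoxymethoxy)phenol | COCOc1cc(O)cc(OCOC)c1OC | intermediate
5 | 2-iodo-4-methoxy-3,5-bis(methoxymethoxy)phenol | COCOc1cc(O)c(I)c(OCOC)c1OC | intermediate
6 | methyl (R)-3-hydroxy-2-methylpropanoate | COC(=O)[C@H](C)CO | starting material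
7 | methyl (R)-3-(benzyloxy)-2-methylpropanoate | COC(=O)[C@H](C)COCc1ccccc1 | intermediate
8 | (R)-3-(benzyloxy)-2-methylpropanal | O=C[C@H](C)COCc1ccccc1 | intermediate
9 | (S)-{[(2-methylbut-3-en-1-yl)oxy]methyl}benzene | C=C[C@H](C)COCc1ccccc1 | intermediate
10 | 4-bromo-2-iodo-1-methoxybenzene | COc1ccc(Br)cc1I | starting material
11 | 9-[(3S)-4-(benzyloxy)-3-methylbutyl]-9-borabicyclo[3.3.1]nonane | B1(CC[C@H](C)COCc2ccccc2)C2CCCC1CCC2 | intermediate
12 | 2-[(3S)-4-(benzyloxy)-3-methylbutyl]-4-bromo-1-methoxybenzene | COc1ccc(Br)cc1CC[C@H](C)COCc1ccccc1 | intermediate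
13 | ({3-[(3S)-4-(benzyloxy)-3-methylbutyl]-4-methoxyphenyl}ethynyl)trimethylsilane | COc1ccc(C#C[Si](C)(C)C)cc1CC[C@H](C)COCc1ccccc1 | intermediate
14 | 2-[(3S)-4-(benzyloxy)-3-methylbutyl]-4-ethynyl-1-methoxybenzene | C#Cc1ccc(OC)c(CC[C@H](C)COCc2ccccc2)c1 | intermediate
15 | carbon monoxide | [C-]#[O+] | starting material
16 | 3-{3-[(3S)-4-(benzyloxy)-3-methylbutyl]-4-methoxyphenyl}-1-[2-hydroxy-5-methoxy-4,6-bis(methoxymethoxy)phenyl]prop-2-yn-1-one | COCOc1cc(O)c(C(=O)C#Cc2ccc(OC)c(CC[C@H](C)COCc3ccccc3)c2)c(OCOC)c1OC | intermediate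
17 | 3-{3-[(3S)-4-(benzyloxy)-3-methylbutyl]-4-methoxyphenyl}-3-(diethylamino)-1-[2-hydroxy-5-methoxy-4,6-bis(methoxymethoxy)phenyl]prop-2-en-1-one (alkene geometry not defined) | COCOc1cc(O)c(C(=O)C=C(N(CC)CC)c2ccc(OC)c(CC[C@H](C)COCc3ccccc3)c2)c(OCOC)c1OC | intermediate
18 | 2-{3-[(3S)-4-(benzyloxy)-3-methylbutyl]-4-methoxyphenyl}-6-methoxy-5,7-bis(methoxymethoxy)-4H-chromen-4-one | COCOc1cc2oc(-c3ccc(OC)c(CC[C@H](C)COCc4ccccc4)c3)cc(=O)c2c(OCOC)c1OC | intermediate
19 | 2-{3-[(3S)-4-(benzyloxy)-3-methylbutyl]-4-methoxyphenyl}-5,7-dihydroxy-6-methoxy-4H-chromen-4-one | COc1c(O)cc2oc(-c3ccc(OC)c(CC[C@H](C)COCc4ccccc4)c3)cc(=O)c2c1O | intermediate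
20 | 7-(benzyloxy)-2-{3-[(3S)-4-(benzyloxy)-3-methylbutyl]-4-methoxyphenyl}-5-hydroxy-6-methoxy-4H-chromen-4-one | COc1c(OCc5ccccc5)cc2oc(-c3ccc(OC)c(CC[C@H](C)COCc4ccccc4)c3)cc(=O)c2c1O | intermediate
21 | 7-(benzyloxy)-2-{3-[(3S)-4-(benzyloxy)-3-methylbutyl]-4-methoxyphenyl}-5,6-dimethoxy-4H-chromen-4-one | COc1c(OCc5ccccc5)cc2oc(-c3ccc(OC)c(CC[C@H](C)COCc4ccccc4)c3)cc(=O)c2c1OC | intermediate
22 | 3-lithio derivative of 21 (C3–Li) | COc1c(OCc5ccccc5)cc2oc(-c3ccc(OC)c(CC[C@H](C)COCc4ccccc4)c3)c([Li])c(=O)c2c1OC | intermediate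
23 | dimethyl [7-(benzyloxy)-2-{3-[(3S)-4-(benzyloxy)-3-methylbutyl]-4-methoxyphenyl}-5,6-dimethoxy-4-oxo-4H-chromen-3-yl]boronate | COc1c(OCc5ccccc5)cc2oc(-c3ccc(OC)c(CC[C@H](C)COCc4ccccc4)c3)c(B(OC)OC)c(=O)c2c1OC | intermediate
24 | 7-(benzyloxy)-2-{3-[(3S)-4-(benzyloxy)-3-methylbutyl]-4-methoxyphenyl}-3-hydroxy-5,6-dimethoxy-4H-chromen-4-one | COc1c(OCc5ccccc5)cc2oc(-c3ccc(OC)c(CC[C@H](C)COCc4ccccc4)c3)c(O)c(=O)c2c1OC | intermediate
25 | 3,7-dihydroxy-2-{3-[(3S)-4-hydroxy-3-methylbutyl]-4-methoxyphenyl}-5,6-dimethoxy-4H-chromen-4-one | COc1ccc(-c2oc3cc(O)c(OC)c(OC)c3c(=O)c2O)cc1CC[C@H](C)CO | target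

**Step count**

Total: 15 steps (3 to iodophenol 5, 6 to alkyne 14, 6 from the key step to the target).
Longest linear sequence: 12 steps (6 → 25, steps 4–15).

**Steps most likely to fail, with fallbacks**

Step 10. On the hindered, electron-rich aryl iodide, direct (non-carbonylative) alkynylation followed by closure to a 2-arylbenzofuran, aminocarbonylation by diethylamine, or five-membered closure to an aurone may outrun the desired sequence. The fallback builds the same ynone without palladium and CO. It sets out from phenol 4 and alkyne 14 and returns at 18. Phenol 4 is ortho-formylated under magnesium mediation (MgCl2, Et3N, paraformaldehyde, MeCN, reflux) to 2-hydroxy-5-methoxy-4,6-bis(methoxymethoxy)benzaldehyde F1. Only one ortho position type exists, so the regiochemistry is again fixed by symmetry. F1 is converted to its lithium phenoxide with LiN(SiMe3)2 and treated with the lithium acetylide of 14 (n-BuLi, THF, −78 °C). This should give 3-{3-[(3S)-4-(benzyloxy)-3-methylbutyl]-4-methoxyphenyl}-1-[2-hydroxy-5-methoxy-4,6-bis(methoxymethoxy)phenyl]prop-2-yn-1-ol F2 as a mixture of carbinol epimers, which does not matter. Oxidation with MnO2 in CH2Cl2 gives ynone 16. Diethylamine in ethanol at rt to 60 °C takes 16 through enaminone 17 to flavone 18, and the route continues with step 11.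

Step 14. Addition of the amide base at C2 with pyranone ring opening, or incomplete C3 metalation beside the crowded peri-methoxy carbonyl, may leave much of 21 unconverted. The fallback replaces the anionic route by electrophilic oxidation. It sets out from 21 and returns at 24. Dimethyldioxirane in acetone at 0 °C should epoxidise the C2–C3 double bond to 7-(benzyloxy)-2-{3-[(3S)-4-(benzyloxy)-3-methylbutyl]-4-methoxyphenyl}-5,6-dimethoxy-2,3-epoxychroman-4-one F3, as both epoxide configurations. Catalytic TsOH in CH2Cl2 then opens the epoxide and tautomerises it to flavonol 24, and the route continues with step 15.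

Step 6. Enolisation of the α-methyl aldehyde 8 during the work-up of step 5 or under the basic ylide may erode the enantiopurity of the side chain, and over-reduction in step 5 lowers throughput. The fallback avoids any aldehyde. It sets out from ester 7 and returns at 12. Reduction with LiAlH4 in THF gives (S)-3-(benzyloxy)-2-methylpropan-1-ol F4. Appel bromination (CBr4, PPh3, CH2Cl2) gives (R)-{[(3-bromo-2-methylpropoxy]methyl}benzene F5. Magnesium in THF converts F5 to (R)-[3-(benzyloxy)-2-methylpropyl]magnesium bromide F6, which is not isolated. Coupling of F6 with commercial 4-bromo-2-(bromomethyl)-1-methoxybenzene (COc1ccc(Br)cc1CBr) under Li2CuCl4 catalysis in THF at −20 → 0 °C should give 12, with the aryl bromide untouched. The stereocentre never sits next to a carbonyl after the ester stage. The route continues with step 8.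

**Further compounds**

F1 | step 10 | 2-hydroxy-5-methoxy-4,6-bis(methoxymethoxy)benzaldehyde | COCOc1cc(O)c(C=O)c(OCOC)c1OC
F2 | step 10 | 3-{3-[(3S)-4-(benzyloxy)-3-methylbutyl]-4-methoxyphenyl}-1-[2-hydroxy-5-methoxy-4,6-bis(methoxymethoxy)phenyl]prop-2-yn-1-ol (carbinol epimers) | COCOc1cc(O)c(C(O)C#Cc2ccc(OC)c(CC[C@H](C)COCc3ccccc3)c2)c(OCOC)c1OC
F3 | step 14 | 7-(benzyloxy)-2-{3-[(3S)-4-(benzyloxy)-3-methylbutyl]-4-methoxyphenyl}-5,6-dimethoxy-2,3-epoxychroman-4-one (both epoxide configurations) | COc1c(OCc5ccccc5)cc2OC3(c4ccc(OC)c(CC[C@H](C)COCc6ccccc6)c4)OC3C(=O)c2c1OC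
F4 | step 6 | (S)-3-(benzyloxy)-2-methylpropan-1-ol | OC[C@H](C)COCc1ccccc1
F5 | step 6 | (R)-{[(3-bromo-2-methylpropoxy]methyl}benzene | BrC[C@H](C)COCc1ccccc1
F6 | step 6 | (R)-[3-(benzyloxy)-2-methylpropyl]magnesium bromide | Br[Mg]C[C@H](C)COCc1ccccc1
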